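Of 150 mM of substrate, the north-west run with 12.0 mM of free catalyst still holds 96.3 mM at 34 h, and the west run with 18.0 mM holds 86.7 mM. The north-west run slows from 3.60 mM/h over its first stretch to 0.417 mM/h over its last, though it has lost a third of its substrate. The east run, charged with 75.0 mM of product, ends at 96.5 mM, so I set product aside and watch the catalyst.

| setting | north-west | east | west | north-east |
|---|---|---|---|---|
| substrate | 150 mM | 150 mM | 150 mM | 150 mM |
| free catalyst | 12.0 mM | 12.0 mM | 18.0 mM | 25.0 mM |
| product |  | 75.0 mM |  |  |
| time |  |  |  | 34 h |

| run | time / h | [substrate] / mM |
|---|---|---|
| north-west run | 5.7 | 129.5 |
| north-west run | 11 | 118.7 |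
| north-west run | 17 | 109.1 |
| north-west run | 23 | 103.0 |
| north-west run | 28 | 98.8 |
| north-west run | 34 | 96.3 |
| east run | 5.7 | 129.6 |
| east run | 11 | 116.7 |
| east run | 17 | 110.6 |
| east run | 23 | 104.2 |
| east run | 28 | 100.1 |
| east run | 34 | 96.5 |
| west run | 5.7 | 124.7 |
| west run | 11 | 108.6 |
| west run | 17 | 98.4 |
| west run | 23 | 91.8 |
| west run | 28 | 88.0 |
| west run | 34 | 86.7 |

(readings scatter by 0.8 mM)

- Overall: substrate -> product, with free catalyst as catalyst.
- Constant volume, constant temperature.
- An order is taken over about fifteen percent of the charge, up and down.

* the exponent of [free catalyst] in the starting rate at the charge of the north-west run (at the point where two percent of the substrate have become product)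
* substrate in the north-east run at 34 h, as a share of the substrate charged

To compare the north-west and west runs I take the logarithm of charge over substrate left, the pseudo-first-order measure. In the north-west run it reaches 0.443 at the last reading, from an opening slope of 0.0258 /h over the first reading. So its working life, the hours at opening pace that would give that final logarithm, is 17.2 h. In the west run the logarithm reaches 0.548 from a slope of 0.0324 /h, and the working life reads 16.9 h. The west run therefore ends lower than the north-west run through a steeper opening, on a working life that reads the same within the scatter.

Those two slopes give me an order in free catalyst of 0.564. That takes the opening slope of the north-east run, with 25.0 mM, to 0.0390 /h, and 17.2 h of working life leaves 51.1 % of its substrate at 34 h. The forecast gives a higher order of 0.75 and a higher share of 53.5 %, saying of the slowing: “This suggests the catalyst is dying.”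

The flask gives an order of 0.81 and a share of 49.0 %, and the forecast's two values count as right within the tolerance set for the questions.

    2 free catalyst ⇌ catalyst dimer, settled at all times (31.90 /M)
    free catalyst + substrate → product + free catalyst (3.031 /M/h)
    free catalyst → spent catalyst (0.1231 /h)
    2 substrate → homo dimer (0.01912 /M/h)

The passing of free catalyst into spent catalyst holds the north-east run up at 49.0 %: the simulated north-east run without that step falls to 22.6 %, which lies 31 percentage points below the forecast's 53.5 %, so a repeat should watch for the flattening. That simulated run keeps its catalyst for the full 34 h, so its logarithm stands for the opening pace over that time, and the working life of the north-east run reads 16.3 h.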